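**Strategy.** The dihydrofuran ring (O1, C2, C3, C3a, C7a) is disconnected at C2–C3. C3 is benzylic to C3a and its hydroxymethyl carbon can stand at the ester level, while C2–H lies α to O1 and 1,5 to C3; a donor/acceptor rhodium carbene at C3 can therefore insert into an aryl ether O–CH2 group. One operation forms C2–C3, closes the last ring and sets C2 (catalyst) and C3 (equilibration to trans). The precursor is an aryl diazoacetate whose ortho oxygen carries the complete, silylated cyclohexane; its three stereocentres derive from C1' (Diels–Alder), relayed by hydroxyl-directed epoxidation and trans-diaxial methanolysis.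

Key step: step 9

Locants: benzofuran numbering (O1, C2, C3, C3a, C7a); the cyclohexane is C1'–C6', with C1' bonded to C2, C3' bearing OH and C4' bearing OMe.

Assumption: the facial preference of the chiral catalyst in step 1 is taken by analogy with simpler substrates of the same class; this catalyst exists in either mirror-image form, so a reversed sense would be met by using the antipode. The catalyst in step 9 also exists in both forms, and its enantiomer is chosen so that the 2S ester is formed.

Step 1
Reactants: 1 2-bromoacrolein; 2 buta-1,3-diene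
Product: 3 (R)-1-bromocyclohex-3-ene-1-carbaldehyde
Conditions: (S)-2-butyl-4-(1H-indol-3-ylmethyl)-3-tosyl-1,3,2-oxazaborolidin-5-one (10 mol%), excess 2, CH2Cl2, −78 → −40 °C
Reagents that add atoms: none
Why: Enantioselective Lewis-acid-catalysed Diels–Alder reaction; the boron-bound 2-bromoacrolein is shielded on one face by the indole of the tryptophan-derived catalyst, so the diene should add to the open face and set C1' as (R).

Step 2
Reactants: 3 (R)-1-bromocyclohex-3-ene-1-carbaldehyde
Product: 4 [(R)-1-bromocyclohex-3-en-1-yl]methanol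
Conditions: NaBH4, MeOH–CH2Cl2, −40 → 0 °C; AcOH quench
Reagents that add atoms: none
Why: Chemoselective borohydride 1,2-reduction of the aldehyde at low temperature; the tertiary C–Br bond and the stereocentre are untouched.

Step 3
Reactants: 5 methyl 3-(4-hydroxy-3-methoxyphenyl)propanoate
Product: 6 methyl 3-(4-hydroxy-3-iodo-5-methoxyphenyl)propanoate
Conditions: I2, NaHCO3, THF–H2O, 0 °C → rt
Reagents that add atoms: iodine, II
Why: Electrophilic aromatic iodination of the phenoxide; the para position is blocked, so iodine should enter the only free position ortho to the phenolic oxygen (the future C3a).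

Step 4
Reactants: 4 [(R)-1-bromocyclohex-3-en-1-yl]methanol; 6 methyl 3-(4-hydroxy-3-iodo-5-methoxyphenyl)propanoate
Product: 8 methyl 3-(4-{[(1S)-1-hydroxycyclohex-3-en-1-yl]methoxy}-3-iodo-5-methoxyphenyl)propanoate, via spiro-epoxide 7 (not isolated)
Conditions: Cs2CO3, DMF, 80 °C
Reagents that add atoms: none
Why: Intramolecular Williamson closure of the bromohydrin to spiro-epoxide 7 inverts C1' (R → S), and the phenoxide of 6 then opens 7 by SN2 attack at its CH2 terminus, which leaves the C1'–O bond and its configuration intact.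

Step 5
Reactants: 8 methyl 3-(4-{[(1S)-1-hydroxycyclohex-3-en-1-yl]methoxy}-3-iodo-5-methoxyphenyl)propanoate
Product: 9 methyl 3-(4-{[(1S,3S,6R)-3-hydroxy-7-oxabicyclo[4.1.0]heptan-3-yl]methoxy}-3-iodo-5-methoxyphenyl)propanoate (epoxide oxygen cis to the tertiary OH)
Conditions: VO(acac)2 (5 mol%), t-BuOOH, CH2Cl2, 0 °C → rt
Reagents that add atoms: tert-butyl hydroperoxide, CC(C)(C)OO
Why: Hydroxyl-directed vanadium-catalysed epoxidation; the vanadate ester of the axial tertiary homoallylic alcohol delivers oxygen to the alkene face syn to OH, which sets C3' and C4' relative to C1'.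

Step 6
Reactants: 9 cis-epoxy alcohol
Product: 10 methyl 3-(4-{[(1S,3S,4S)-1,3-dihydroxy-4-methoxycyclohexyl]methoxy}-3-iodo-5-methoxyphenyl)propanoate
Conditions: MeOH, camphor-10-sulfonic acid (10 mol%), CH2Cl2, 0 °C → rt
Reagents that add atoms: methanol, CO
Why: Acid-catalysed trans-diaxial (Fürst–Plattner) epoxide opening; with CH2OAr equatorial and the axial OH hydrogen-bonded to the epoxide oxygen, methanol should attack C4' (the carbon remote from the electron-withdrawing C1') with inversion, giving C3'–OH cis to C1'–OH and C4'–OMe trans to C3'–OH.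

Step 7
Reactants: 10 diol methyl ether
Product: 11 methyl 3-(3-iodo-5-methoxy-4-{[(1S,3S,4S)-4-methoxy-1,3-bis(triethylsilyloxy)cyclohexyl]methoxy}phenyl)propanoate
Conditions: TESOTf, 2,6-lutidine, CH2Cl2, −78 → 0 °C
Reagents that add atoms: triethylsilyl trifluoromethanesulfonate, CC[Si](CC)(CC)OS(=O)(=O)C(F)(F)F
Why: Silyl triflate silylation is strong enough for the tertiary and the secondary hydroxyl, and both must be masked to prevent O–H insertion of the later carbene.

Step 8
Reactants: 11 bis-silyl aryl iodide; 12 ethyl diazoacetate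
Product: 13 ethyl 2-diazo-2-[3-methoxy-2-{[(1S,3S,4S)-4-methoxy-1,3-bis(triethylsilyloxy)cyclohexyl]methoxy}-5-(3-methoxy-3-oxopropyl)phenyl]acetate
Conditions: Pd(PPh3)4 (5 mol%), Ag2CO3, Et3N, toluene, rt
Reagents that add atoms: none
Why: Palladium-catalysed cross-coupling of an aryl iodide with the C–H bond of an acceptor diazo compound (oxidative addition, silver-assisted iodide abstraction, palladation of the diazo carbon, reductive elimination) keeps the diazo group, and the silyl ethers and the methyl ester are inert at room temperature.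

Step 9
Reactants: 13 aryl diazoacetate
Product: 15 ethyl (2S,3S)-7-methoxy-2-[(1S,3S,4S)-4-methoxy-1,3-bis(triethylsilyloxy)cyclohexyl]-5-(3-methoxy-3-oxopropyl)-2,3-dihydro-1-benzofuran-3-carboxylate (trans ester), via cis ester 14 (not isolated)
Conditions: Rh2(PTTL)4 [dirhodium tetrakis(N-phthaloyl-tert-leucinate)] (1 mol%, enantiomer chosen for the 2S configuration), toluene, −40 → 0 °C, slow addition of 13; then DBU, 50 °C
Reagents that add atoms: none
Why: Rh2(PTTL)4 expels N2 from 13 to give an electrophilic donor/acceptor rhodium carbene at C3, which inserts into one O1-activated C–H bond of the O–CH2 group through a concerted, asynchronous three-centre transition state and so forms C2–C3. The closest known reaction is the dirhodium-catalysed intramolecular C–H insertion of ortho-alkoxyaryl diazoacetates to 2,3-dihydrobenzofuran-3-carboxylates. The dihydrofuran ring closes in the 1,5-insertion mode, through a five-membered cyclic transition state made of C3, C3a, C7a, O1 and C2. C2 is controlled by the chiral carboxylate pocket of the catalyst, which selects one of the two diastereotopic hydrogens (the adjacent C1' is locally almost symmetric and exerts little bias of its own), and C3 is controlled thermodynamically, DBU equilibrating the kinetic cis ester 14 through its enolate to the trans ester 15, in which the ester and the bulky C2 substituent are anti. The step needs site selectivity, secured because only the O–CH2 hydrogens are both oxygen-activated and 1,5 to the carbene (C3'–H, C4'–H and silyl C–H bonds would require seven-membered or larger transition states), and chemoselectivity over O–H insertion and carbene dimerisation, secured by silylation of both hydroxyls and slow addition at low temperature. Ring opening by retro-oxa-Michael reaction during the equilibration is stereoelectronically disfavoured (it is the reverse of a 5-endo-trig closure), so C2 should not be scrambled.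

Step 10
Reactants: 15 trans ester
Product: 17 target, via bis-silyl diol 16 (not isolated)
Conditions: LiAlH4, THF, 0 °C; then 2 M HCl, MeOH, rt
Reagents that add atoms: none
Why: Hydride reduction converts both esters into primary alcohols without touching C3, and the acidic work-up hydrolyses the two triethylsilyl ethers; no stereocentre is affected.

**Compound list**

1 | 2-bromoacrolein (2-bromoprop-2-enal) | C=C(Br)C=O | starting material
2 | buta-1,3-diene | C=CC=C | starting material
3 | (R)-1-bromocyclohex-3-ene-1-carbaldehyde | O=C[C@@]1(Br)CCC=CC1 | intermediate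
4 | [(R)-1-bromocyclohex-3-en-1-yl]methanol | OC[C@@]1(Br)CCC=CC1 | intermediate
5 | methyl 3-(4-hydroxy-3-methoxyphenyl)propanoate | COc1cc(CCC(=O)OC)ccc1O | starting material
6 | methyl 3-(4-hydroxy-3-iodo-5-methoxyphenyl)propanoate | COc1cc(CCC(=O)OC)cc(I)c1O | intermediate
7 | (S)-1-oxaspiro[2.5]oct-5-ene | C1O[C@]12CCC=CC2 | intermediate (not isolated)
8 | methyl 3-(4-{[(1S)-1-hydroxycyclohex-3-en-1-yl]methoxy}-3-iodo-5-methoxyphenyl)propanoate | COc1cc(CCC(=O)OC)cc(I)c1OC[C@]1(O)CCC=CC1 | intermediate
9 | methyl 3-(4-{[(1S,3S,6R)-3-hydroxy-7-oxabicyclo[4.1.0]heptan-3-yl]methoxy}-3-iodo-5-methoxyphenyl)propanoate | COc1cc(CCC(=O)OC)cc(I)c1OC[C@]1(O)CC[C@H]2O[C@H]2C1 | intermediate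
10 | methyl 3-(4-{[(1S,3S,4S)-1,3-dihydroxy-4-methoxycyclohexyl]methoxy}-3-iodo-5-methoxyphenyl)propanoate | COc1cc(CCC(=O)OC)cc(I)c1OC[C@]1(O)CC[C@H](OC)[C@@H](O)C1 | intermediate
11 | methyl 3-(3-iodo-5-methoxy-4-{[(1S,3S,4S)-4-methoxy-1,3-bis(triethylsilyloxy)cyclohexyl]methoxy}phenyl)propanoate | COc1cc(CCC(=O)OC)cc(I)c1OC[C@]1(O[Si](CC)(CC)CC)CC[C@H](OC)[C@@H](O[Si](CC)(CC)CC)C1 | intermediate
12 | ethyl diazoacetate | CCOC(=O)C=[N+]=[N-] | starting material
13 | ethyl 2-diazo-2-[3-methoxy-2-{[(1S,3S,4S)-4-methoxy-1,3-bis(triethylsilyloxy)cyclohexyl]methoxy}-5-(3-methoxy-3-oxopropyl)phenyl]acetate | COc1cc(CCC(=O)OC)cc(C(=[N+]=[N-])C(=O)OCC)c1OC[C@]1(O[Si](CC)(CC)CC)CC[C@H](OC)[C@@H](O[Si](CC)(CC)CC)C1 | intermediate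
14 | ethyl (2S,3R)-7-methoxy-2-[(1S,3S,4S)-4-methoxy-1,3-bis(triethylsilyloxy)cyclohexyl]-5-(3-methoxy-3-oxopropyl)-2,3-dihydro-1-benzofuran-3-carboxylate (cis) | COc1cc(CCC(=O)OC)cc2c1O[C@H]([C@]1(O[Si](CC)(CC)CC)CC[C@H](OC)[C@@H](O[Si](CC)(CC)CC)C1)[C@@H]2C(=O)OCC | intermediate (not isolated)
15 | ethyl (2S,3S)-7-methoxy-2-[(1S,3S,4S)-4-methoxy-1,3-bis(triethylsilyloxy)cyclohexyl]-5-(3-methoxy-3-oxopropyl)-2,3-dihydro-1-benzofuran-3-carboxylate (trans) | COc1cc(CCC(=O)OC)cc2c1O[C@H]([C@]1(O[Si](CC)(CC)CC)CC[C@H](OC)[C@@H](O[Si](CC)(CC)CC)C1)[C@H]2C(=O)OCC | intermediate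
16 | 3-{(2S,3R)-3-(hydroxymethyl)-7-methoxy-2-[(1S,3S,4S)-4-methoxy-1,3-bis(triethylsilyloxy)cyclohexyl]-2,3-dihydro-1-benzofuran-5-yl}propan-1-ol | COc1cc(CCCO)cc2c1O[C@H]([C@]1(O[Si](CC)(CC)CC)CC[C@H](OC)[C@@H](O[Si](CC)(CC)CC)C1)[C@H]2CO | intermediate (not isolated)
17 | (1S,3S,4S)-1-[(2S,3R)-3-(hydroxymethyl)-5-(3-hydroxypropyl)-7-methoxy-2,3-dihydro-1-benzofuran-2-yl]-4-methoxycyclohexane-1,3-diol | COc1cc(CCCO)cc2c1O[C@H]([C@]1(O)CC[C@H](OC)[C@@H](O)C1)[C@H]2CO | target

**Step count.** Total: 10 steps. Longest linear sequence: 9 steps (steps 1, 2 and 4–10, from 2-bromoacrolein).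

**Steps most likely to fail**

Step 9. What may go wrong: insufficient discrimination between the two diastereotopic O–CH2 hydrogens. The reacting methylene is neopentylic and C1' is locally almost symmetric, so the catalyst pocket alone must select, and control at C2 may be lost. The fallback moves the stereocontrol from the catalyst to a covalently bound auxiliary on the carbene ester and sets out from 11. Commercial (S)-2-hydroxy-1-(pyrrolidin-1-yl)propan-1-one is acylated with bromoacetyl bromide (pyridine, CH2Cl2) to the lactamide bromoacetate F1. N,N'-Ditosylhydrazine and DBU convert it into the lactamide diazoacetate F2. Coupling of F2 with 11 under the conditions of step 8 should give the auxiliary-bearing aryl diazoacetate F3. Insertion with Rh2(DOSP)4 [dirhodium tetrakis(N-(4-dodecylbenzenesulfonyl)prolinate)] (the enantiomer matched to the auxiliary) in CH2Cl2 should then give the trans auxiliary ester F4 directly, the lactamide carbonyl biasing one face of the carbene. LiAlH4 in THF cleaves the auxiliary ester and reduces the side-chain ester, and the route is rejoined at 16, which the acidic work-up of step 10 takes on to 17.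

Step 8. What may go wrong: slow oxidative addition into the hindered, electron-rich aryl iodide, with competing palladium-mediated decomposition of the diazoacetate. The fallback builds the arylacetate first and introduces the diazo group afterwards; it sets out from 11. Negishi coupling with the Reformatsky reagent BrZnCH2CO2Et (Pd2(dba)3, XPhos, THF, 60 °C) should give the ethyl arylacetate F5. Regitz diazo transfer (4-acetamidobenzenesulfonyl azide, DBU, MeCN) acts only on the aryl-activated methylene, not on the side-chain ester, and rejoins the route at 13.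

Step 5. What may go wrong: weak direction by the hindered tertiary homoallylic hydroxyl, so that slow, undirected epoxidation erodes facial selectivity. The fallback delivers the C3' oxygen through a tether and sets out from 8. The sodium alkoxide of 8 (NaH, THF, 0 °C) is carboxylated with CO2 and cyclised with I2 to the cyclic iodocarbonate F6. Only the six-membered carbonate can form, so oxygen adds to C3' on the face of the C1' oxygen and iodine ends up trans at C4'. K2CO3 in MeOH cleaves the carbonate, the C3' alkoxide displaces the trans-diaxial iodide, and the route is rejoined at 9.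

**Further compounds**

F1 | step 9 | (S)-1-oxo-1-(pyrrolidin-1-yl)propan-2-yl 2-bromoacetate | C[C@H](OC(=O)CBr)C(=O)N1CCCC1
F2 | step 9 | (S)-1-oxo-1-(pyrrolidin-1-yl)propan-2-yl 2-diazoacetate | C[C@H](OC(=O)C=[N+]=[N-])C(=O)N1CCCC1
F3 | step 9 | (S)-1-oxo-1-(pyrrolidin-1-yl)propan-2-yl 2-diazo-2-[3-methoxy-2-{[(1S,3S,4S)-4-methoxy-1,3-bis(triethylsilyloxy)cyclohexyl]methoxy}-5-(3-methoxy-3-oxopropyl)phenyl]acetate | COc1cc(CCC(=O)OC)cc(C(=[N+]=[N-])C(=O)O[C@@H](C)C(=O)N2CCCC2)c1OC[C@]1(O[Si](CC)(CC)CC)CC[C@H](OC)[C@@H](O[Si](CC)(CC)CC)C1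
F4 | step 9 | (S)-1-oxo-1-(pyrrolidin-1-yl)propan-2-yl (2S,3S)-7-methoxy-2-[(1S,3S,4S)-4-methoxy-1,3-bis(triethylsilyloxy)cyclohexyl]-5-(3-methoxy-3-oxopropyl)-2,3-dihydro-1-benzofuran-3-carboxylate | COc1cc(CCC(=O)OC)cc2c1O[C@H]([C@]1(O[Si](CC)(CC)CC)CC[C@H](OC)[C@@H](O[Si](CC)(CC)CC)C1)[C@H]2C(=O)O[C@@H](C)C(=O)N1CCCC1
F5 | step 8 | ethyl 2-[3-methoxy-2-{[(1S,3S,4S)-4-methoxy-1,3-bis(triethylsilyloxy)cyclohexyl]methoxy}-5-(3-methoxy-3-oxopropyl)phenyl]acetate | COc1cc(CCC(=O)OC)cc(CC(=O)OCC)c1OC[C@]1(O[Si](CC)(CC)CC)CC[C@H](OC)[C@@H](O[Si](CC)(CC)CC)C1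
F6 | step 5 | methyl 3-(3-iodo-4-{[(1S,5S,6S)-6-iodo-3-oxo-2,4-dioxabicyclo[3.3.1]nonan-1-yl]methoxy}-5-methoxyphenyl)propanoate | COc1cc(CCC(=O)OC)cc(I)c1OC[C@]1(OC(=O)O2)CC[C@H](I)[C@@H]2C1
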